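**Plan**
1. The heptane chain is numbered from C1 (benzylic CH2 at the catechol ring) to C7 (benzylic CH2 at the guaiacyl ring). The target is the (3S,5R), 3,5-syn diacetate, and it is chiral only because the two aryl ends differ.
2. Retrosynthesis: three O-benzyl groups and the O5 acetyl are removed. One C1–H is then replaced by a C1–O5 bond, which folds O5, C5, C4, C3, C2 and C1 into a tetrahydropyran. A Prins disconnection cuts this ring at C1–C2 (together with C1–O5 and C3–O) into 3,4-bis(benzyloxy)benzaldehyde and a C2–C7 homoallylic alcohol, and the alcohol is cut at C4–C5 into allyl and a 3-arylpropanal.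
3. Enabling feature: O5 lies 1,5 to C1, and O3 sits on the carbon that becomes the cationic ring position 4. C1 is benzylic and para to the C4' oxygen of the catechol ring, so the C1–O5 bond is easy to make (conjugated oxocarbenium ion) and easy to erase (ionisation, then hydride capture).
4. Forward order: guaiacyl C5–C7 aldehyde, allylation (C4–C5), Prins union with the catechol aldehyde (the only ring formed, and a temporary one), inversion at C3, reductive ring opening, acetylation of O5, debenzylation.
5. Stereochemistry: C5 (R) comes from a reagent-controlled Brown allylation. C3 is set by 1,3-induction from C5 in the chair Prins transition state (4,6-cis) and is then inverted by SN2 in a Mitsunobu acetylation to the 3,5-syn array. The ring stereocentre at C1 is temporary.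

Key step: step 4

Assumption: 1 and 6 are taken as catalogue chemicals, and (−)-Ipc2BOMe denotes the reagent of the (+)-α-pinene series.

Step 1
Reactants: 1 4-(3-hydroxypropyl)-2-methoxyphenol (dihydroconiferyl alcohol)
Product: 2 3-[4-(benzyloxy)-3-methoxyphenyl]propan-1-ol
Conditions: BnBr, K2CO3, acetone, reflux
Reagents that add atoms: benzyl bromide, BrCc1ccccc1
Why: Williamson etherification, in which carbonate deprotonates only the phenol, so the primary alcohol should stay free.

Step 2
Reactants: 2 3-[4-(benzyloxy)-3-methoxyphenyl]propan-1-ol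
Product: 3 3-[4-(benzyloxy)-3-methoxyphenyl]propanal
Conditions: TEMPO (cat.), PhI(OAc)2, CH2Cl2, rt
Reagents that add atoms: none
Why: Oxoammonium (TEMPO) oxidation should stop at the aldehyde in the absence of water and leave the benzyl ether and the electron-rich ring untouched.

Step 3
Reactants: 3 3-[4-(benzyloxy)-3-methoxyphenyl]propanal
Product: 5 (R)-1-[4-(benzyloxy)-3-methoxyphenyl]hex-5-en-3-ol, via diisopinocampheylborinate 4 (not isolated)
Conditions: (−)-Ipc2BOMe, allylMgBr, Et2O, −78 °C to rt; then 3, −78 °C; NaOH, H2O2, rt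
Reagents that add atoms: allylmagnesium bromide, C=CC[Mg]Br; (−)-B-methoxydiisopinocampheylborane, COB([C@@H]1C[C@@H]2C[C@H]([C@H]1C)C2(C)C)[C@@H]1C[C@@H]2C[C@H]([C@H]1C)C2(C)C (its boron and isopinocampheyl groups stay only in 4)
Why: Brown allylation, in which the allyl group passes through a closed chair transition state and the isopinocampheyl groups of the (+)-α-pinene series direct it to the Si face of an unbranched aldehyde, which sets C5 as R before oxidative work-up frees the alcohol.

Step 4
Reactants: 5 (R)-1-[4-(benzyloxy)-3-methoxyphenyl]hex-5-en-3-ol; 6 3,4-bis(benzyloxy)benzaldehyde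
Product: 9 (2R,4S,6R)-2-[3,4-bis(benzyloxy)phenyl]-6-{2-[4-(benzyloxy)-3-methoxyphenyl]ethyl}tetrahydro-2H-pyran-4-ol, via oxocarbenium trifluoroacetate 7 (not isolated), via tetrahydropyranyl trifluoroacetate 8 (not isolated)
Conditions: TFA, CH2Cl2, 0 °C to rt; evaporate; K2CO3 (cat.), MeOH, rt
Reagents that add atoms: trifluoroacetic acid, OC(=O)C(F)(F)F
Why: TFA condenses 5 and 6 with loss of water to the (E)-oxocarbenium ion 7, in which O5 is doubly bonded to C1; the terminal alkene carbon C2 attacks C1, the charge that develops at C3 is quenched by trifluoroacetate to give 8, and catalytic methanolysis of this labile ester frees 9. The closest known reaction type is the acid-mediated Prins cyclisation of secondary homoallylic alcohols with aromatic aldehydes to all-cis 2,6-disubstituted tetrahydropyran-4-ols, which is established for 2-aryl-6-(2-arylethyl) members of the diarylheptanoid class. The one ring that closes (O5–C5–C4–C3–C2–C1) forms in a 6-endo-trig mode at the alkene through a chair transition state. The C5 stereocentre controls both new centres: its arylethyl chain takes an equatorial place, the aryl group on C1 follows into the second equatorial place (2,6-cis, a temporary centre erased in step 6), and the nucleophile enters at C3 along the equatorial direction in which the chair cation is best stabilised (4,6-cis), so that C3 should arise as one predictable epimer, deliberately the one that step 5 inverts. The step needs ring closure to outrun 2-oxonia-Cope rearrangement and allyl transfer, which would exchange side chains and erode the configuration at C5, and here 7 is the aryl-conjugated and therefore lower-energy partner of that equilibrium, so the rearrangement is uphill. It also needs the alkene to win over the guaiacyl ring as nucleophile, which a six-membered against a seven-membered transition state secures, and the aryl benzyl ethers to outlast dilute TFA, which they should because they could ionise only to an unstabilised primary benzyl cation.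

Step 5
Reactants: 9 (2R,4S,6R)-2-[3,4-bis(benzyloxy)phenyl]-6-{2-[4-(benzyloxy)-3-methoxyphenyl]ethyl}tetrahydro-2H-pyran-4-ol
Product: 10 (2R,4R,6R)-2-[3,4-bis(benzyloxy)phenyl]-6-{2-[4-(benzyloxy)-3-methoxyphenyl]ethyl}tetrahydro-2H-pyran-4-yl acetate
Conditions: PPh3, DIAD, AcOH, THF, 0 °C to rt
Reagents that add atoms: acetic acid, CC(=O)O
Why: Mitsunobu reaction, in which acetate displaces the activated equatorial C–O bond by SN2 along the open axial trajectory, inverting ring C4 (chain C3) to the 4,6-trans, 3,5-syn arrangement of the target and installing the first acetate in the same operation.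

Step 6
Reactants: 10 (2R,4R,6R)-2-[3,4-bis(benzyloxy)phenyl]-6-{2-[4-(benzyloxy)-3-methoxyphenyl]ethyl}tetrahydro-2H-pyran-4-yl acetate
Product: 11 (3S,5R)-1-[3,4-bis(benzyloxy)phenyl]-7-[4-(benzyloxy)-3-methoxyphenyl]-5-hydroxyheptan-3-yl acetate
Conditions: Et3SiH (excess), TFA, CH2Cl2, 0 °C; aq. NaHCO3
Reagents that add atoms: none
Why: Kursanov–Parnes ionic hydrogenation, in which the protonated ring oxygen leaves C1 as a secondary benzylic cation stabilised by the para benzyloxy group and the silane delivers hydride to it, while the primary PhCH2–OAr bonds cannot ionise and the C5–O and C3–O bonds, and hence both stereocentres, stay intact.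

Step 7
Reactants: 11 (3S,5R)-1-[3,4-bis(benzyloxy)phenyl]-7-[4-(benzyloxy)-3-methoxyphenyl]-5-hydroxyheptan-3-yl acetate
Product: 12 (3S,5R)-1-[3,4-bis(benzyloxy)phenyl]-7-[4-(benzyloxy)-3-methoxyphenyl]heptane-3,5-diyl diacetate
Conditions: Ac2O, pyridine, DMAP (cat.), CH2Cl2, rt
Reagents that add atoms: acetic anhydride, CC(=O)OC(C)=O
Why: DMAP-catalysed acylation of the only free hydroxyl group proceeds with retention at C5, and a 1,3-acetyl shift in 11 would be harmless because both oxygens end as acetates.

Step 8
Reactants: 12 (3S,5R)-1-[3,4-bis(benzyloxy)phenyl]-7-[4-(benzyloxy)-3-methoxyphenyl]heptane-3,5-diyl diacetate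
Product: 13 (3S,5R)-1-(3,4-dihydroxyphenyl)-7-(4-hydroxy-3-methoxyphenyl)heptane-3,5-diyl diacetate
Conditions: H2 (1 atm), 10% Pd/C, EtOAc–EtOH, rt, filtration under argon
Reagents that add atoms: none
Why: Catalytic hydrogenolysis should cleave the three aryl benzyl ethers under neutral conditions, whereas the two secondary acetates are neither benzylic nor allylic and should survive.

**Compound list**
1 | 4-(3-hydroxypropyl)-2-methoxyphenol (dihydroconiferyl alcohol) | COc1cc(CCCO)ccc1O | starting material
2 | 3-[4-(benzyloxy)-3-methoxyphenyl]propan-1-ol | COc1cc(CCCO)ccc1OCc1ccccc1 | intermediate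
3 | 3-[4-(benzyloxy)-3-methoxyphenyl]propanal | COc1cc(CCC=O)ccc1OCc1ccccc1 | intermediate
4 | (R)-1-[4-(benzyloxy)-3-methoxyphenyl]hex-5-en-3-yl diisopinocampheylborinate | COc1cc(CC[C@H](CC=C)OB([C@@H]2C[C@@H]3C[C@H]([C@H]2C)C3(C)C)[C@@H]2C[C@@H]3C[C@H]([C@H]2C)C3(C)C)ccc1OCc1ccccc1 | intermediate
5 | (R)-1-[4-(benzyloxy)-3-methoxyphenyl]hex-5-en-3-ol | COc1cc(CC[C@H](CC=C)O)ccc1OCc1ccccc1 | intermediate
6 | 3,4-bis(benzyloxy)benzaldehyde | O=Cc1ccc(OCc2ccccc2)c(OCc2ccccc2)c1 | starting material
7 | (E)-oxocarbenium ion from 5 and 6 (O5=C1), as its trifluoroacetate | COc1cc(CC[C@H](CC=C)/[O+]=C/c2ccc(OCc3ccccc3)c(OCc3ccccc3)c2)ccc1OCc1ccccc1.[O-]C(=O)C(F)(F)F | intermediate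
8 | (2R,4S,6R)-2-[3,4-bis(benzyloxy)phenyl]-6-{2-[4-(benzyloxy)-3-methoxyphenyl]ethyl}tetrahydro-2H-pyran-4-yl trifluoroacetate (all-cis) | COc1cc(CC[C@@H]2C[C@H](OC(=O)C(F)(F)F)C[C@H](c3ccc(OCc4ccccc4)c(OCc4ccccc4)c3)O2)ccc1OCc1ccccc1 | intermediate
9 | (2R,4S,6R)-2-[3,4-bis(benzyloxy)phenyl]-6-{2-[4-(benzyloxy)-3-methoxyphenyl]ethyl}tetrahydro-2H-pyran-4-ol (all-cis) | COc1cc(CC[C@@H]2C[C@H](O)C[C@H](c3ccc(OCc4ccccc4)c(OCc4ccccc4)c3)O2)ccc1OCc1ccccc1 | intermediate
10 | (2R,4R,6R)-2-[3,4-bis(benzyloxy)phenyl]-6-{2-[4-(benzyloxy)-3-methoxyphenyl]ethyl}tetrahydro-2H-pyran-4-yl acetate (2,6-cis, axial acetate) | COc1cc(CC[C@@H]2C[C@@H](OC(C)=O)C[C@H](c3ccc(OCc4ccccc4)c(OCc4ccccc4)c3)O2)ccc1OCc1ccccc1 | intermediate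
11 | (3S,5R)-1-[3,4-bis(benzyloxy)phenyl]-7-[4-(benzyloxy)-3-methoxyphenyl]-5-hydroxyheptan-3-yl acetate | COc1cc(CC[C@H](C[C@H](CCc2ccc(OCc3ccccc3)c(OCc3ccccc3)c2)OC(C)=O)O)ccc1OCc1ccccc1 | intermediate
12 | (3S,5R)-1-[3,4-bis(benzyloxy)phenyl]-7-[4-(benzyloxy)-3-methoxyphenyl]heptane-3,5-diyl diacetate | COc1cc(CC[C@H](C[C@H](CCc2ccc(OCc3ccccc3)c(OCc3ccccc3)c2)OC(C)=O)OC(C)=O)ccc1OCc1ccccc1 | intermediate
13 | (3S,5R)-1-(3,4-dihydroxyphenyl)-7-(4-hydroxy-3-methoxyphenyl)heptane-3,5-diyl diacetate | COc1cc(CC[C@H](C[C@H](CCc2ccc(O)c(O)c2)OC(C)=O)OC(C)=O)ccc1O | target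

Total step count: 8. Longest linear sequence: 8 steps (1 to 13); 6 enters in step 4.

**Steps most likely to fail**

1. Step 4.
   - What may go wrong: the strongly stabilised oxocarbenium ion may close slowly. Reversible 2-oxonia-Cope rearrangement and allyl transfer could then exchange side chains and erode the configuration at C5, and long acid contact could start to remove benzyl groups.
   - Fallback, from 5 and back at 12: the same C1–C2 bond is made with reversed polarity. Boc2O and DMAP convert 5 into the tert-butyl carbonate F1. IBr in toluene at low temperature closes F1 to the cis-iodomethyl cyclic carbonate F2 (iodocarbonate cyclisation, 1,3-syn induction through a chair with both substituents equatorial). K2CO3 in MeOH turns F2 into the syn-epoxy alcohol F3.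
   - Magnesium and commercial 3,4-bis(benzyloxy)benzyl chloride give the benzylmagnesium chloride F4. With catalytic CuI in THF at low temperature, F4 opens the epoxide at its CH2 terminus to give the syn-diol F5. Ac2O, pyridine and DMAP convert F5 into 12.

2. Step 6.
   - What may go wrong: the benzylic cation may lose a proton, after which the now allylic C3 acetate could ionise. The acetate carbonyl may take part at C1, or the cation may alkylate another electron-rich ring before hydride arrives.
   - Fallback, from 10 and back at 13: heterogeneous hydrogenolysis replaces the ionic reduction. H2 over Pd(OH)2/C in EtOH–AcOH removes the three benzyl groups and then cleaves the ring C1–O5 bond, which is now benzylic to a free 4-hydroxyaryl group. This is the reaction type by which 2-aryltetrahydrofuran lignans are opened, and it gives the triphenol hydroxy acetate F6.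
   - Ac2O and pyridine give the pentaacetate F7. NH4OAc in aqueous MeOH then removes only the three aryl acetates, whose phenoxide leaving groups make them far more labile than the alkyl acetates, to give 13.

3. Step 5.
   - What may go wrong: elimination to a dihydropyran, or incomplete inversion at the ring carbinol.
   - Fallback, from 9 and back at 10: the centre is reset through the ketone. Dess–Martin periodinane oxidises 9 to the tetrahydropyran-4-one F8. L-Selectride in THF at −78 °C attacks along the equatorial direction and gives the axial alcohol F9. Ac2O, pyridine and DMAP convert F9 into 10.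

**Further compounds**
F1 | step 4 | tert-butyl (R)-1-[4-(benzyloxy)-3-methoxyphenyl]hex-5-en-3-yl carbonate | COc1cc(CC[C@H](CC=C)OC(=O)OC(C)(C)C)ccc1OCc1ccccc1
F2 | step 4 | (4R,6R)-4-(iodomethyl)-6-{2-[4-(benzyloxy)-3-methoxyphenyl]ethyl}-1,3-dioxan-2-one (cis) | COc1cc(CC[C@@H]2C[C@H](CI)OC(=O)O2)ccc1OCc1ccccc1
F3 | step 4 | (2R)-4-[4-(benzyloxy)-3-methoxyphenyl]-1-[(2R)-oxiran-2-yl]butan-2-ol | COc1cc(CC[C@H](C[C@@H]2CO2)O)ccc1OCc1ccccc1
F4 | step 4 | 3,4-bis(benzyloxy)benzylmagnesium chloride | Cl[Mg]Cc1ccc(OCc2ccccc2)c(OCc2ccccc2)c1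
F5 | step 4 | (3S,5R)-1-[3,4-bis(benzyloxy)phenyl]-7-[4-(benzyloxy)-3-methoxyphenyl]heptane-3,5-diol | COc1cc(CC[C@H](C[C@H](CCc2ccc(OCc3ccccc3)c(OCc3ccccc3)c2)O)O)ccc1OCc1ccccc1
F6 | step 6 | (3S,5R)-1-(3,4-dihydroxyphenyl)-5-hydroxy-7-(4-hydroxy-3-methoxyphenyl)heptan-3-yl acetate | COc1cc(CC[C@H](C[C@H](CCc2ccc(O)c(O)c2)OC(C)=O)O)ccc1O
F7 | step 6 | (3S,5R)-1-(3,4-diacetoxyphenyl)-7-(4-acetoxy-3-methoxyphenyl)heptane-3,5-diyl diacetate | COc1cc(CC[C@H](C[C@H](CCc2ccc(OC(C)=O)c(OC(C)=O)c2)OC(C)=O)OC(C)=O)ccc1OC(C)=O
F8 | step 5 | (2R,6R)-2-[3,4-bis(benzyloxy)phenyl]-6-{2-[4-(benzyloxy)-3-methoxyphenyl]ethyl}tetrahydro-4H-pyran-4-one | COc1cc(CC[C@@H]2CC(=O)C[C@H](c3ccc(OCc4ccccc4)c(OCc4ccccc4)c3)O2)ccc1OCc1ccccc1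
F9 | step 5 | (2R,4R,6R)-2-[3,4-bis(benzyloxy)phenyl]-6-{2-[4-(benzyloxy)-3-methoxyphenyl]ethyl}tetrahydro-2H-pyran-4-ol (axial alcohol) | COc1cc(CC[C@@H]2C[C@@H](O)C[C@H](c3ccc(OCc4ccccc4)c(OCc4ccccc4)c3)O2)ccc1OCc1ccccc1
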